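## Analysis of the target

Compound 16 is a benzoic acid with four ring substituents. C1 carries CO2H and C4 (para) carries OCH3. C3 and C5, the two carbons flanking the methoxy carbon, carry two different allylic chains through benzylic CH2 groups, and C2 and C6 are CH. The short arm is (2E)-4-hydroxy-3-methylbut-2-enyl and the long arm is (2E,4R)-4-hydroxy-3,7-dimethylocta-2,6-dienyl. Both share the unit Ar–CH2–CH=C(CH3)–C–O and differ only in what the oxygen-bearing carbon carries (H or a prenyl group). The single stereocentre, C4' of the long arm, is a secondary alcohol that is allylic to the (E)-C2'=C3' olefin and homoallylic to the isopropylidene end. It has no neighbouring centre to relay from, so it must be set by reagent or catalyst control. The sensitive features are the two benzylic–allylic CH2 groups (olefin migration into conjugation with the ring), the two allylic alcohols (ionization and allylic transposition under acid), the E geometry of two trisubstituted olefins, and the free acid. The real difficulty is differentiation. C3 and C5 of a 4-oxygenated benzoate are equivalent, so a preformed ring forces either a statistical choice between two identical arms or two separate ortho-functionalization sequences. The feature the plan exploits is the ring segment C3–C4(OCH3)–C5, with the carboxyl carbon C1 para to oxygen and hydrogen on C2 and C6. This is the pattern produced when a 3-substituted 2-pyrone-5-carboxylate (supplying C5, C6, C1 and C2) and a 1-methoxyalkyne (supplying C4 with its oxygen and C3 with its chain) combine with loss of the lactone bridge.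

## Retrosynthetic reasoning

**16 back to 14.** The acid and the primary alcohol of 16 are unmasked last. One operation removes the silyl ether and the methyl ester of 14, passing through 15. Both groups are present from the fragments onward, so no protecting-group step is added in the middle of the route.

**14 back to 11.** The long arm of 14 is cut at three places.
- The C6'=C7' olefin is traced to the terminal vinyl group of 13, by a cross-metathesis that exchanges a methylene for an isopropylidene.
- The C4'–C5' bond of 13 is traced to enal 12 and an allylboron reagent under a chiral Brønsted acid. This is where the (R) centre is set.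
- The C2'=C3' olefin of 12 is traced to the allyl group of 11 by a second cross-metathesis, which gives the E enal under thermodynamic control.

These cuts are placed after the ring construction because an aldehyde or a free alcohol would not tolerate an ynol ether, whereas a bare allyl group is inert. The long arm is thereby reduced to three carbons at the stage of the key step.

**11 back to 9 and 6 (key disconnection).** The benzene ring of 11 is cut at C2–C3 and C4–C5, and a lactone bridge is added back across C2 and C5. This leaves 2-pyrone 9, which holds C5 (with the allyl group), C6, C1 (with the ester) and C2. It also leaves ynol ether 6, which holds C4 (with the methoxy group) and C3 (with the protected short arm). The cut is made here for two reasons. It places the two arms on two different fragments, so they are different from the outset. The polarity of the fragments also dictates one orientation, with the ester para to the methoxy group and the methoxy carbon between the two chains. The forward reaction has to form two C–C bonds, expel the bridge by decarboxylation and aromatize, without an oxidant and without touching three olefins.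

**9 back to 7.** The allyl–C3 bond of 9 is cut to bromopyrone 8 and an allyltin reagent (Stille coupling). 8 is traced to commercial 7 by bromination at the only nucleophilic ring position. Two steps give the diene.

**6 back to 1 and 4.** The propargylic C–C bond of 6 is cut to methoxyacetylide 5, made in the flask from chloroacetal 4, and allylic chloride 3. 3 comes from 2 by silylation, and 2 from vinyl oxirane 1 by SN2' opening with chloride. This first step creates the E-trisubstituted olefin of the short arm.

## Alternatives that were turned down

**Alternative 1:** This is the textbook route, in which both aryl–CH2 bonds are disconnected from a preformed ring. Methyl 4-hydroxybenzoate A1 would be O-allylated and rearranged (aromatic Claisen) twice, then O-methylated to methyl 4-methoxy-3,5-di(prop-2-en-1-yl)benzoate A2. Double cross-metathesis would give the bis-enal methyl 4-methoxy-3,5-bis[(2E)-3-methyl-4-oxobut-2-en-1-yl]benzoate A3. One aldehyde would then be allylated and the other reduced. It was turned down because the two arms of A2 and A3 are homotopic (exchanged by the twofold axis through C1 and C4). No reagent or catalyst can prefer one, so the mono-functionalization is statistical. A sequential variant that completes one arm before the second rearrangement must carry an allylic oxygen function through a Claisen step near 200 °C. It also spends about five steps before the arms differ at all.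

**Alternative 2:** This is a biomimetic route: prenyl transfer, then allylic oxidation. A1 would be C-alkylated ortho with a prenyl and a geranyl electrophile and O-methylated to methyl 3-[(2E)-3,7-dimethylocta-2,6-dien-1-yl]-4-methoxy-5-(3-methylbut-2-en-1-yl)benzoate A4. The two hydroxyl groups would then be introduced by late allylic oxidation. It was turned down on mechanistic grounds. A4 holds three trisubstituted olefins and several allylic positions of similar reactivity. Selenium-based allylic oxidation goes to the E methyl group of an isopropylidene terminus, which is right for the prenyl arm. In the geranyl arm the same preference leads to C8', not to the C4' methylene. Nothing in such an oxidation controls the configuration at C4'. Phenoxide C-alkylation also gives O- and C-alkylated and polyalkylated mixtures.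

**Alternative 3:** This is another ring construction, a normal-demand Diels–Alder/decarboxylation. The 4-methoxy-2-pyrone carrying both chains, 3-[(2E)-4-{[tert-butyl(dimethyl)silyl]oxy}-3-methylbut-2-en-1-yl]-4-methoxy-5-(prop-2-en-1-yl)-2H-pyran-2-one A5, would react with a propiolate ester to give 11. It was turned down for three reasons. Both chains must be put on one small heterocycle by two successive C-alkylations of a 4-hydroxypyrone, with O- versus C-alkylation and C3 versus C5 to be controlled, so the convergence of the chosen route is lost. An electron-rich pyrone and a propiolate need much higher temperatures. The orientation rests on a weaker coefficient bias, so para/meta mixtures are to be expected.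

Key step: step 6

Remark on the chemistry: 1, 4 and 7 are taken as commercial, and the sense of induction in step 8 is assigned from the accepted chair transition-state model of phosphoric-acid-catalysed allylboration ((R)-catalyst, Re-face addition).

## Route

Step 1
Reactants: 1 2-methyl-2-vinyloxirane (racemic)
Product: 2 (2E)-4-chloro-2-methylbut-2-en-1-ol
Conditions: TiCl4, CH2Cl2, −85 °C; then aq. HCl
Reagents that add atoms: titanium tetrachloride, Cl[Ti](Cl)(Cl)Cl
Why: Lewis-acid activation of the vinyl oxirane and SN2' delivery of chloride to the vinyl terminus should open the ring; reaction through the favoured s-trans conformer gives the E-trisubstituted olefin, and any minor Z isomer is removed by chromatography here or at 3.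

Step 2
Reactants: 2 (2E)-4-chloro-2-methylbut-2-en-1-ol
Product: 3 tert-butyl{[(2E)-4-chloro-2-methylbut-2-en-1-yl]oxy}dimethylsilane
Conditions: TBSCl, imidazole, DMF, 0 °C to rt
Reagents that add atoms: tert-butyldimethylsilyl chloride, CC(C)(C)[Si](C)(C)Cl
Why: Standard silylation of a primary alcohol; the silyl ether masks the hydroxyl group against the acetylide of step 3 and keeps a free OH away from the ynol ether.

Step 3
Reactants: 4 2-chloro-1,1-dimethoxyethane; 3 tert-butyl{[(2E)-4-chloro-2-methylbut-2-en-1-yl]oxy}dimethylsilane
Product: 6 tert-butyl{[(2E)-6-methoxy-2-methylhex-2-en-5-yn-1-yl]oxy}dimethylsilane, via sodium methoxyacetylide 5 (not isolated)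
Conditions: NaNH2 (3.0 equiv, 4 in slight excess), NH3(l), −33 °C; then 3 in THF, −33 °C to rt
Reagents that add atoms: none
Why: Two eliminations (of methanol, then of HCl) and a deprotonation convert the chloroacetal into the alkoxyacetylide, the classical entry to 1-alkoxyalkynes. SN2 alkylation at the primary allylic carbon of 3 keeps the E geometry, because SN2' attack would have to occur at the fully substituted olefin carbon. Keeping the amide as the limiting reagent avoids base-mediated migration of the skipped enyne.

Step 4
Reactants: 7 methyl 2-oxo-2H-pyran-5-carboxylate (methyl coumalate)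
Product: 8 methyl 3-bromo-2-oxo-2H-pyran-5-carboxylate
Conditions: Br2, CH2Cl2, 0 °C to rt; then Et3N, 0 °C
Reagents that add atoms: bromine, BrBr
Why: Bromination by addition–elimination should occur at C3, the only nucleophilic ring carbon (α to the lactone carbonyl and conjugated with the ring oxygen), since C5 is blocked by the ester.

Step 5
Reactants: 8 methyl 3-bromo-2-oxo-2H-pyran-5-carboxylate
Product: 9 methyl 2-oxo-3-(prop-2-en-1-yl)-2H-pyran-5-carboxylate
Conditions: CH2=CHCH2SnBu3, Pd(PPh3)4 (5 mol %, zerovalent palladium), toluene, 80 °C
Reagents that add atoms: allyltributylstannane, C=CC[Sn](CCCC)(CCCC)CCCC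
Why: Stille coupling; 3-bromo-2-pyrones undergo oxidative addition readily at the C3–Br bond, and allyl is among the fastest groups to transfer from tin.

Step 6
Reactants: 9 methyl 2-oxo-3-(prop-2-en-1-yl)-2H-pyran-5-carboxylate; 6 tert-butyl{[(2E)-6-methoxy-2-methylhex-2-en-5-yn-1-yl]oxy}dimethylsilane
Product: 11 methyl 3-[(2E)-4-{[tert-butyl(dimethyl)silyl]oxy}-3-methylbut-2-en-1-yl]-4-methoxy-5-(prop-2-en-1-yl)benzoate, via bicyclic lactone cycloadduct 10 (not isolated)
Conditions: toluene, 120 °C, sealed tube, argon, 2,6-di-tert-butyl-4-methylphenol (cat.)
Reagents that add atoms: none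
Why: The electron-poor 2-pyrone 9 (lactone carbonyl plus C5 ester) and the electron-rich alkyne 6 should combine in an inverse-electron-demand Diels–Alder reaction to the bridged lactone 10, which loses CO2 by retro-[4+2] at the reaction temperature and is aromatic at once, so no oxidant is needed. The closest known reaction type is the cycloaddition–decarboxylation of coumalate esters and other ester-substituted 2-pyrones with enol ethers, ketene acetals and heteroatom-substituted alkynes, which gives benzoates with the donor para to the ester. The benzene ring is the one ring closed: an intermolecular [4+2] cycloaddition makes the C2–C3 and C4–C5 bonds of the arene (pyrone C6 to the alkyne carbon remote from oxygen, pyrone C3 to the methoxy-bearing carbon), and cycloreversion of the lactone bridge follows. No stereocentre is created in 11; the two bridgehead centres of 10 arise and vanish in the same operation, and the E olefin of 6 is a spectator. The selectivity the step needs is regioselectivity, and matched polarity secures it: the largest LUMO coefficient of 9 lies at C6 (β to the ester, δ to the lactone carbonyl) and the largest HOMO coefficient of 6 at the alkyne carbon β to oxygen, so bonding in this sense should run ahead in an asynchronous transition state and place OCH3 para to the ester and between the two chains. Chemoselectivity follows from the nucleophilicity of the ynol ether, which far exceeds that of the monosubstituted and trisubstituted olefins present. A methyl ynol ether is chosen because it has no β-hydrogen on the O-alkyl group, which closes the retro-ene fragmentation to a ketene that limits ethyl and tert-butyl ynol ethers on heating, and because it delivers the methyl ether of the target directly.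

Step 7
Reactants: 11 methyl 3-[(2E)-4-{[tert-butyl(dimethyl)silyl]oxy}-3-methylbut-2-en-1-yl]-4-methoxy-5-(prop-2-en-1-yl)benzoate
Product: 12 methyl 3-[(2E)-4-{[tert-butyl(dimethyl)silyl]oxy}-3-methylbut-2-en-1-yl]-4-methoxy-5-[(2E)-3-methyl-4-oxobut-2-en-1-yl]benzoate
Conditions: methacrolein (5 equiv), second-generation Hoveyda–Grubbs catalyst RuCl2(=CH-C6H4-2-OiPr)(H2IMes) (5 mol %), 1,4-benzoquinone (10 mol %), CH2Cl2, 40 °C
Reagents that add atoms: methacrolein, CC(=C)C=O
Why: Olefin cross-metathesis of a terminal olefin with an electron-poor 1,1-disubstituted enal, which does not homodimerize, should give the E-trisubstituted enal under thermodynamic control. The trisubstituted olefin of the short arm is far less reactive, and benzoquinone suppresses migration of the allyl double bond by ruthenium hydrides.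

Step 8
Reactants: 12 methyl 3-[(2E)-4-{[tert-butyl(dimethyl)silyl]oxy}-3-methylbut-2-en-1-yl]-4-methoxy-5-[(2E)-3-methyl-4-oxobut-2-en-1-yl]benzoate
Product: 13 methyl 3-[(2E)-4-{[tert-butyl(dimethyl)silyl]oxy}-3-methylbut-2-en-1-yl]-5-[(2E,4R)-4-hydroxy-3-methylhepta-2,6-dien-1-yl]-4-methoxybenzoate
Conditions: allylB(pin) (1.3 equiv), (R)-3,3'-bis(2,4,6-triisopropylphenyl)-1,1'-binaphthyl-2,2'-diyl hydrogen phosphate (5 mol %), toluene, 4 Å MS, −30 °C
Reagents that add atoms: allylboronic acid pinacol ester, C=CCB1OC(C)(C)C(C)(C)O1
Why: Chiral-phosphoric-acid-catalysed allylboration through a closed six-membered chair transition state; the catalyst activates the boronate by hydrogen bonding to a boronate oxygen and, in the (R) series, should direct the allyl group to the Re face of the aldehyde, which gives the (R) carbinol (alkenyl ranks above allyl CH2). The ester, silyl ether and olefins are inert to the boronate.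

Step 9
Reactants: 13 methyl 3-[(2E)-4-{[tert-butyl(dimethyl)silyl]oxy}-3-methylbut-2-en-1-yl]-5-[(2E,4R)-4-hydroxy-3-methylhepta-2,6-dien-1-yl]-4-methoxybenzoate
Product: 14 methyl 3-[(2E)-4-{[tert-butyl(dimethyl)silyl]oxy}-3-methylbut-2-en-1-yl]-5-[(2E,4R)-4-hydroxy-3,7-dimethylocta-2,6-dien-1-yl]-4-methoxybenzoate
Conditions: 2-methyl-2-butene (large excess), second-generation Grubbs catalyst RuCl2(=CHPh)(PCy3)(H2IMes) (5 mol %), CH2Cl2, rt
Reagents that add atoms: 2-methyl-2-butene, CC=C(C)C
Why: Cross-metathesis with 2-methyl-2-butene exchanges the terminal methylene for an isopropylidene group; the monosubstituted olefin is by far the most reactive site, and the reaction is stopped when it is consumed so that the trisubstituted olefins are spared. The carbinol centre is not involved.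

Step 10
Reactants: 14 methyl 3-[(2E)-4-{[tert-butyl(dimethyl)silyl]oxy}-3-methylbut-2-en-1-yl]-5-[(2E,4R)-4-hydroxy-3,7-dimethylocta-2,6-dien-1-yl]-4-methoxybenzoate
Product: 16 3-[(2E,4R)-4-hydroxy-3,7-dimethylocta-2,6-dien-1-yl]-5-[(2E)-4-hydroxy-3-methylbut-2-en-1-yl]-4-methoxybenzoic acid, via diol methyl ester 15 (not isolated)
Conditions: Bu4NF, THF, 0 °C to rt; then LiOH, H2O, MeOH, 40 °C; then 1 M HCl to pH 4, 0 °C
Reagents that add atoms: lithium hydroxide, [Li+].[OH-]
Why: Fluoride desilylation followed in the same flask by saponification of the unhindered methyl benzoate. Brief acidification in the cold to pH 4 protonates the carboxylate without ionizing the allylic alcohols, so the (R) centre and both E olefins should be retained.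

## Compound list

1 | 2-methyl-2-vinyloxirane (racemic) | CC1(C=C)CO1 | starting material
2 | (2E)-4-chloro-2-methylbut-2-en-1-ol | ClC/C=C(\C)CO | intermediate
3 | tert-butyl{[(2E)-4-chloro-2-methylbut-2-en-1-yl]oxy}dimethylsilane | ClC/C=C(\C)CO[Si](C)(C)C(C)(C)C | intermediate
4 | 2-chloro-1,1-dimethoxyethane | COC(CCl)OC | starting material
5 | sodium methoxyacetylide | [Na+].[C-]#COC | intermediate (not isolated)
6 | tert-butyl{[(2E)-6-methoxy-2-methylhex-2-en-5-yn-1-yl]oxy}dimethylsilane | COC#CC/C=C(\C)CO[Si](C)(C)C(C)(C)C | intermediate
7 | methyl 2-oxo-2H-pyran-5-carboxylate (methyl coumalate) | COC(=O)C1=COC(=O)C=C1 | starting material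
8 | methyl 3-bromo-2-oxo-2H-pyran-5-carboxylate | COC(=O)C1=COC(=O)C(Br)=C1 | intermediate
9 | methyl 2-oxo-3-(prop-2-en-1-yl)-2H-pyran-5-carboxylate | COC(=O)C1=COC(=O)C(CC=C)=C1 | intermediate
10 | methyl 6-[(2E)-4-{[tert-butyl(dimethyl)silyl]oxy}-3-methylbut-2-en-1-yl]-5-methoxy-3-oxo-4-(prop-2-en-1-yl)-2-oxabicyclo[2.2.2]octa-5,7-diene-7-carboxylate (racemic) | C=CCC12C(=O)OC(C(C/C=C(\C)CO[Si](C)(C)C(C)(C)C)=C1OC)C(C(=O)OC)=C2 | intermediate (not isolated)
11 | methyl 3-[(2E)-4-{[tert-butyl(dimethyl)silyl]oxy}-3-methylbut-2-en-1-yl]-4-methoxy-5-(prop-2-en-1-yl)benzoate | COC(=O)c1cc(CC=C)c(OC)c(C/C=C(\C)CO[Si](C)(C)C(C)(C)C)c1 | intermediate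
12 | methyl 3-[(2E)-4-{[tert-butyl(dimethyl)silyl]oxy}-3-methylbut-2-en-1-yl]-4-methoxy-5-[(2E)-3-methyl-4-oxobut-2-en-1-yl]benzoate | COC(=O)c1cc(C/C=C(\C)C=O)c(OC)c(C/C=C(\C)CO[Si](C)(C)C(C)(C)C)c1 | intermediate
13 | methyl 3-[(2E)-4-{[tert-butyl(dimethyl)silyl]oxy}-3-methylbut-2-en-1-yl]-5-[(2E,4R)-4-hydroxy-3-methylhepta-2,6-dien-1-yl]-4-methoxybenzoate | COC(=O)c1cc(C/C=C(\C)[C@H](O)CC=C)c(OC)c(C/C=C(\C)CO[Si](C)(C)C(C)(C)C)c1 | intermediate
14 | methyl 3-[(2E)-4-{[tert-butyl(dimethyl)silyl]oxy}-3-methylbut-2-en-1-yl]-5-[(2E,4R)-4-hydroxy-3,7-dimethylocta-2,6-dien-1-yl]-4-methoxybenzoate | COC(=O)c1cc(C/C=C(\C)[C@H](O)CC=C(C)C)c(OC)c(C/C=C(\C)CO[Si](C)(C)C(C)(C)C)c1 | intermediate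
15 | methyl 3-[(2E,4R)-4-hydroxy-3,7-dimethylocta-2,6-dien-1-yl]-5-[(2E)-4-hydroxy-3-methylbut-2-en-1-yl]-4-methoxybenzoate | COC(=O)c1cc(C/C=C(\C)[C@H](O)CC=C(C)C)c(OC)c(C/C=C(\C)CO)c1 | intermediate (not isolated)
16 | 3-[(2E,4R)-4-hydroxy-3,7-dimethylocta-2,6-dien-1-yl]-5-[(2E)-4-hydroxy-3-methylbut-2-en-1-yl]-4-methoxybenzoic acid | COc1c(C/C=C(\C)CO)cc(C(=O)O)cc1C/C=C(\C)[C@H](O)CC=C(C)C | target

## Step count and least certain steps

Total step count: 10. Longest linear sequence: 8 steps (steps 1, 2, 3, 6, 7, 8, 9, 10). The pyrone branch (steps 4 and 5) joins at step 6.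

**Step 6 (key step).** The cycloaddition may be too slow, because bond formation at C3 of 9 creates a quaternary bridgehead next to the allyl group. Thermal oligomerization or adventitious hydration of the ynol ether would then compete. Erosion of the regioselectivity is a second possible failure.

The fallback changes the approach to a preformed benzene ring with an aryl–allyl cross-coupling. It sets out from 3 and comes back at 11.
- Purchased methyl 3-bromo-4-hydroxybenzoate F1 is O-allylated (allyl bromide, K2CO3, acetone) to methyl 3-bromo-4-(prop-2-en-1-yloxy)benzoate F2.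
- Aromatic Claisen rearrangement (N,N-diethylaniline, 200 °C) to the only free ortho position should give methyl 3-bromo-4-hydroxy-5-(prop-2-en-1-yl)benzoate F3.
- O-Methylation (MeI, K2CO3, DMF) gives methyl 3-bromo-4-methoxy-5-(prop-2-en-1-yl)benzoate F4.
- Miyaura borylation (B2pin2, KOAc, PdCl2(dppf) as divalent palladium precatalyst, dioxane, 80 °C) gives methyl 4-methoxy-3-(prop-2-en-1-yl)-5-(4,4,5,5-tetramethyl-1,3,2-dioxaborolan-2-yl)benzoate F5.
- Suzuki–Miyaura coupling of F5 with allylic chloride 3 (Pd(PPh3)4, K2CO3, THF/H2O, 60 °C) gives 11. It runs through a π-allyl palladium intermediate and should couple at the unsubstituted terminus with retention of the olefin geometry.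

**Step 3.** Base-mediated migration of the skipped enyne (the propargylic–allylic CH2) to an allene or conjugated enyne may occur. Attack of amide on the chloride may compete, and the acid-sensitive ynol ether may be lost on isolation.

The fallback changes which electrophile meets the acetylide and moves the attachment of the short arm to the end. It sets out from 5 and 8 and comes back at 11.
- 5 is alkylated with allyl bromide, which should react within minutes at −33 °C, to give distillable 1-methoxypent-4-en-1-yne F6.
- Cycloaddition of F6 with bromopyrone 8 (toluene, 110 °C) should give the aryl bromide methyl 3-bromo-4-methoxy-5-(prop-2-en-1-yl)benzoate F4. It passes through methyl 4-bromo-5-methoxy-3-oxo-6-(prop-2-en-1-yl)-2-oxabicyclo[2.2.2]octa-5,7-diene-7-carboxylate F7, which is not isolated and loses CO2.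
- Borylation to methyl 4-methoxy-3-(prop-2-en-1-yl)-5-(4,4,5,5-tetramethyl-1,3,2-dioxaborolan-2-yl)benzoate F5 and coupling with 3, as described for step 6, return to 11.

**Step 5.** The allyl double bond may migrate into conjugation with the pyrone under palladium hydride catalysis. The electrophilic pyrone may also suffer conjugate addition or ring opening under the coupling conditions.

The fallback carries the halogen through the ring construction and makes the sp2–sp3 bond on the arene. It sets out from 8 and 6 and comes back at 11.
- Cycloaddition of 8, which is more electron-poor than 9, with 6 should give methyl 3-bromo-5-[(2E)-4-{[tert-butyl(dimethyl)silyl]oxy}-3-methylbut-2-en-1-yl]-4-methoxybenzoate F9. It passes through methyl 4-bromo-6-[(2E)-4-{[tert-butyl(dimethyl)silyl]oxy}-3-methylbut-2-en-1-yl]-5-methoxy-3-oxo-2-oxabicyclo[2.2.2]octa-5,7-diene-7-carboxylate F8, which is not isolated.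
- Stille coupling of F9 with allyltributylstannane (Pd(PPh3)4, toluene, 100 °C) gives 11.

**Step 8.** Facial discrimination may be poor for the α-branched enal, or the catalysed pathway may be slow enough at low temperature for the uncatalysed racemic addition to compete.

The fallback sets the stereocentre by enantioselective reduction instead of C–C bond formation. It sets out from 14 of insufficient enantiomeric purity and comes back at 14.
- MnO2 (CH2Cl2, rt) oxidizes the allylic alcohol to the enone methyl 3-[(2E)-4-{[tert-butyl(dimethyl)silyl]oxy}-3-methylbut-2-en-1-yl]-5-[(2E)-3,7-dimethyl-4-oxoocta-2,6-dien-1-yl]-4-methoxybenzoate F10.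
- Corey–Bakshi–Shibata reduction ((S)-2-methyl-CBS-oxazaborolidine, BH3·SMe2, THF, −20 °C) should return (R)-14. The α-methyl alkenyl group acts as the large substituent, as phenyl does in the acetophenone case.

**Step 9.** Secondary metathesis at the trisubstituted olefins may occur, in particular exchange of the silyloxymethyl terminus of the short arm. Ruthenium hydrides may also cause olefin migration or redox isomerization of the allylic alcohol.

The fallback brings in the isopropylidene terminus with the nucleophile, without metathesis. It sets out from 12 and comes back at 14.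
- α-Selective 1,2-addition of prenylbarium chloride (from prenyl chloride and activated barium made from BaI2 and lithium biphenylide; THF, −78 °C) should give methyl 3-[(2E)-4-{[tert-butyl(dimethyl)silyl]oxy}-3-methylbut-2-en-1-yl]-5-[(2E)-4-hydroxy-3,7-dimethylocta-2,6-dien-1-yl]-4-methoxybenzoate (racemic at C4') F11.
- Oxidation of F11 with MnO2 gives methyl 3-[(2E)-4-{[tert-butyl(dimethyl)silyl]oxy}-3-methylbut-2-en-1-yl]-5-[(2E)-3,7-dimethyl-4-oxoocta-2,6-dien-1-yl]-4-methoxybenzoate F10.
- The CBS reduction described for step 8 gives 14.

## Further compounds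

F1 | step 6 | methyl 3-bromo-4-hydroxybenzoate (purchased) | COC(=O)c1ccc(O)c(Br)c1
F2 | step 6 | methyl 3-bromo-4-(prop-2-en-1-yloxy)benzoate | COC(=O)c1ccc(OCC=C)c(Br)c1
F3 | step 6 | methyl 3-bromo-4-hydroxy-5-(prop-2-en-1-yl)benzoate | COC(=O)c1cc(Br)c(O)c(CC=C)c1
F4 | step 6 | methyl 3-bromo-4-methoxy-5-(prop-2-en-1-yl)benzoate | COC(=O)c1cc(Br)c(OC)c(CC=C)c1
F5 | step 6 | methyl 4-methoxy-3-(prop-2-en-1-yl)-5-(4,4,5,5-tetramethyl-1,3,2-dioxaborolan-2-yl)benzoate | COC(=O)c1cc(B2OC(C)(C)C(C)(C)O2)c(OC)c(CC=C)c1
F6 | step 3 | 1-methoxypent-4-en-1-yne | COC#CCC=C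
F7 | step 3 | methyl 4-bromo-5-methoxy-3-oxo-6-(prop-2-en-1-yl)-2-oxabicyclo[2.2.2]octa-5,7-diene-7-carboxylate (racemic) | BrC12C(=O)OC(C(CC=C)=C1OC)C(C(=O)OC)=C2
F8 | step 5 | methyl 4-bromo-6-[(2E)-4-{[tert-butyl(dimethyl)silyl]oxy}-3-methylbut-2-en-1-yl]-5-methoxy-3-oxo-2-oxabicyclo[2.2.2]octa-5,7-diene-7-carboxylate (racemic) | BrC12C(=O)OC(C(C/C=C(\C)CO[Si](C)(C)C(C)(C)C)=C1OC)C(C(=O)OC)=C2
F9 | step 5 | methyl 3-bromo-5-[(2E)-4-{[tert-butyl(dimethyl)silyl]oxy}-3-methylbut-2-en-1-yl]-4-methoxybenzoate | COC(=O)c1cc(Br)c(OC)c(C/C=C(\C)CO[Si](C)(C)C(C)(C)C)c1
F10 | step 8 | methyl 3-[(2E)-4-{[tert-butyl(dimethyl)silyl]oxy}-3-methylbut-2-en-1-yl]-5-[(2E)-3,7-dimethyl-4-oxoocta-2,6-dien-1-yl]-4-methoxybenzoate | COC(=O)c1cc(C/C=C(\C)C(=O)CC=C(C)C)c(OC)c(C/C=C(\C)CO[Si](C)(C)C(C)(C)C)c1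
F11 | step 9 | methyl 3-[(2E)-4-{[tert-butyl(dimethyl)silyl]oxy}-3-methylbut-2-en-1-yl]-5-[(2E)-4-hydroxy-3,7-dimethylocta-2,6-dien-1-yl]-4-methoxybenzoate (racemic at C4') | COC(=O)c1cc(C/C=C(\C)C(O)CC=C(C)C)c(OC)c(C/C=C(\C)CO[Si](C)(C)C(C)(C)C)c1
A1 | alternative 1 | methyl 4-hydroxybenzoate | COC(=O)c1ccc(O)cc1
A2 | alternative 1 | methyl 4-methoxy-3,5-di(prop-2-en-1-yl)benzoate | COC(=O)c1cc(CC=C)c(OC)c(CC=C)c1
A3 | alternative 1 | methyl 4-methoxy-3,5-bis[(2E)-3-methyl-4-oxobut-2-en-1-yl]benzoate | COC(=O)c1cc(C/C=C(\C)C=O)c(OC)c(C/C=C(\C)C=O)c1
A4 | alternative 2 | methyl 3-[(2E)-3,7-dimethylocta-2,6-dien-1-yl]-4-methoxy-5-(3-methylbut-2-en-1-yl)benzoate | COC(=O)c1cc(CC=C(C)C)c(OC)c(C/C=C(\C)CCC=C(C)C)c1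
A5 | alternative 3 | 3-[(2E)-4-{[tert-butyl(dimethyl)silyl]oxy}-3-methylbut-2-en-1-yl]-4-methoxy-5-(prop-2-en-1-yl)-2H-pyran-2-one | O=C1OC=C(CC=C)C(OC)=C1C/C=C(\C)CO[Si](C)(C)C(C)(C)C
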